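| flask | substrate | reagent in the second phase | remark | time | volume of the second phase over the first |
|---|---|---|---|---|---|
| elm | 0.050 M (in portions, 4) | 0.026 M | run made earlier; portions every 20 s |  |  |
| larch | 0.050 M (in portions, 4) | 0.10 M | run made earlier; portions every 20 s |  |  |
| ash | 0.10 M (in portions, 4) | 0.0525 M | run made earlier; portions every 20 s |  |  |
| flask | 0.050 M (in portions, 4) | 0.0525 M | the portions of substrate follow each other after 20 s, the first at the start | 15 min | 1.0 |

| run | time / min | product / % | substrate / % |
|---|---|---|---|
| elm | 1.33 | 1.3 | 99.1 |
| elm | 2.50 | 2.7 | 97.5 |
| elm | 4.00 | 4.6 | 95.2 |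
| elm | 6.00 | 6.5 | 93.4 |
| elm | 10.0 | 11.1 | 88.9 |
| elm | 20.0 | 19.9 | 79.2 |
| larch | 1.33 | 4.2 | 94.9 |
| larch | 2.50 | 10.7 | 88.8 |
| larch | 4.00 | 17.4 | 83.1 |
| larch | 6.00 | 24.5 | 74.8 |
| larch | 10.0 | 38.6 | 60.8 |
| larch | 20.0 | 60.4 | 38.6 |
| ash | 1.50 | 2.8 | 98.6 |
| ash | 5.00 | 9.4 | 91.5 |
| ash | 8.00 | 15.1 | 85.8 |
| ash | 12.0 | 21.1 | 78.9 |
| ash | 20.0 | 29.1 | 71.8 |

(each reading ± 0.5 percentage points)
- in the second phase: reagent in the second phase; everything else is in the first
- charges count per volume of the first phase; a concentration in a rate is the amount of a species over the volume of its own phase; every rate counts per litre of the first phase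
- the earlier runs were read with a standard deviation of 0.5 percentage points
- the earlier runs hold the two phases in the same ratio of volumes as the flask asked about
- product present at 15 min, in percent of the substrate charged
- substrate present at 15 min, in percent of the substrate charged
- concentration of reagent in the reaction phase at 15 min, in M

- Start from early times: at 2.50 min, larch holds 3.96 times the product of elm on 3.85 times the reagent in the second phase, so take the rate as k[substrate][reagent in the second phase].
- Take k from the larch reading at 20.0 min by the integrated second-order law, and multiply it by the flask's charge of reagent in the second phase: each substrate molecule in the flask starts with a chance of loss of 0.0298 min⁻¹.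
- Multiply by the time to get N = 0.446, the flask's time counted in starting lifetimes of substrate.
- Substrate is the limiting reagent in the flask, though barely, so reagent in the second phase falls along with it. The consumed share is then close to N/(1+N).
- My reckoning for the flask is therefore 30.9% product and 69.1% substrate. The runs hold no reading of [reagent in the reaction phase], so I give no value for it.
- Test whether one number is enough: k from elm gives N = 0.427, and k from ash gives 0.385. Ash reads lower than larch but differs from larch in both charges, so keep to larch, which shares the flask's substrate charge.
- The forecast gives 28.5% product, 71.5% substrate and 0.005 M for [reagent in the reaction phase], of which it says: “this is a wide guess”.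
- The flask gives 30.3% product, 69.7% substrate and 5.50 × 10⁻⁴ M for [reagent in the reaction phase], a factor 9.09 below the forecast.

    reagent in the reaction phase ⇌ reagent in the second phase, rate k1*([reagent in the reaction phase] - [reagent in the second phase]/K1) per volume of the first phase (partition coefficient = 57.0, kL = 0.130 s⁻¹)
    substrate + reagent in the reaction phase → product (k = 0.657 M⁻¹ s⁻¹)

- Read N back from the flask: product over substrate is 0.435, against 0.446. The flask is not at rest at 15.0 min, with 69.7% of its substrate and 70.1% of its reagent in the second phase still there. Multiply N by ten and the share gives 81.7% product. Left to 150 min, the flask holds 84.7% product and 15.3% substrate, with [reagent in the reaction phase] down to 1.69 × 10⁻⁴ M.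

The runs were computed with constants of no real substance; the scatter is artificial.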